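With the heptane chain numbered C1–C7 from ring A (the catechol ring) to ring B (the 4-hydroxyphenyl ring), the target is an anti-3,5-diol acetylated on O3. Because C3 carries O3 beside the C4 methylene, that three-atom unit can be read as a monosubstituted oxirane, and the carbinol carbon C5 attached to C4 can be brought in as carbon monoxide. The chain is therefore cut at C4–C5: one cobaltate-mediated carbonylation of an (R)-oxirane tethered to dibenzylated ring A by two methylenes forms C4–C5 and C5–O3, closes an oxetan-2-one ring and leaves C3 untouched. Ring B then enters at the lactone carbonyl, and an O3-directed Evans–Tishchenko reduction sets C5 and acetylates O3.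

Key step: step 4

Remarks: O3 and O5 are the oxygens on C3 and C5. salen = (R,R)-N,N′-bis(3,5-di-tert-butylsalicylidene)cyclohexane-1,2-diamine dianion; salph = N,N′-bis(3,5-di-tert-butylsalicylidene)benzene-1,2-diamine dianion.
Assumption: 3,4-bis(benzyloxy)benzyl chloride and 2-[4-(benzyloxy)phenyl]ethanol are bought as such; the alkyl- and acylcobalt species that exist only inside the catalytic cycle of step 4 are treated in its Why line and carry no number.

Step 1
Reactants: 1 3,4-bis(benzyloxy)benzyl chloride; 2 allylmagnesium bromide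
Product: 3 1,2-bis(benzyloxy)-4-(but-3-en-1-yl)benzene
Conditions: 2 (1.5 equiv, 1 M in Et2O), THF, 0 °C → rt
Reagents that add atoms: none
Why: Direct SN2 coupling of an activated benzylic chloride with the highly nucleophilic allyl Grignard reagent (Grignard–benzyl halide cross-coupling) should join C1 to C2 and bring in C3 and C4 as the terminal alkene, with no stereocentre involved and the aryl benzyl ethers inert.

Step 2
Reactants: 3 1,2-bis(benzyloxy)-4-(but-3-en-1-yl)benzene
Product: 4 rac-2-{2-[3,4-bis(benzyloxy)phenyl]ethyl}oxirane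
Conditions: mCPBA (1.3 equiv), NaHCO3, CH2Cl2, 0 °C → rt
Reagents that add atoms: mCPBA (3-chloroperoxybenzoic acid), OOC(=O)c1cccc(Cl)c1
Why: Prilezhaev epoxidation, in which concerted oxygen transfer from the peracid to the isolated terminal alkene places O3 across C3–C4 as the racemic oxirane, while the bicarbonate buffer keeps 3-chlorobenzoic acid from opening the ring and the benzylated arene is not attacked.

Step 3
Reactants: 4 rac-2-{2-[3,4-bis(benzyloxy)phenyl]ethyl}oxirane
Product: 5 (2R)-2-{2-[3,4-bis(benzyloxy)phenyl]ethyl}oxirane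
Conditions: (R,R)-(salen)Co(OAc) (0.5 mol %, trivalent cobalt, made from the divalent cobalt complex (R,R)-(salen)Co with AcOH in air), H2O (0.55 equiv), THF, 0 °C → rt; chromatography, azeotropic drying with toluene
Reagents that add atoms: none
Why: Jacobsen hydrolytic kinetic resolution, in which the (R,R)-configured cobalt–salen catalyst hydrates the (S)-oxirane at its terminal carbon far faster than the (R)-oxirane, so the C3 stereocentre is selected by the catalyst as the unreacted (R)-enantiomer, which should be separable from the polar diol and can be dried rigorously for the next step.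

Step 4
Reactants: 5 (2R)-2-{2-[3,4-bis(benzyloxy)phenyl]ethyl}oxirane; 6 carbon monoxide
Product: 7 (4R)-4-{2-[3,4-bis(benzyloxy)phenyl]ethyl}oxetan-2-one
Conditions: [(salph)Al(THF)2][Co(CO)4] (2 mol %), CO (60 bar), DME, 50 °C
Reagents that add atoms: none
Why: Coordination of O3 to the cationic aluminium centre polarises the oxirane, and [Co(CO)4]− displaces O3 from the methylene carbon C4 by backside attack, leaving a C4–Co alkyl; migratory insertion of CO turns this into an acyl–Co unit whose carbonyl carbon is C5, and the aluminium-bound O3 alkoxide adds to that carbonyl and expels the cobaltate. The closest known reaction type is the ring-expanding carbonylation of monosubstituted aliphatic epoxides to β-lactones by Lewis acid–tetracarbonylcobaltate ion pairs. The four-membered oxetan-2-one ring (O3, C3, C4, C5) closes in a 4-exo-trig acyl substitution. No stereocentre is created, and C3 keeps its R configuration because the C3–O3 bond is never broken. The step needs attack at C4 and not at C3, and it must stop at the lactone without isomerisation to the methyl ketone or a second carbonylation to the succinic anhydride. The monosubstituted oxirane offers only a primary carbon for backside attack, and an ether solvent, moderate temperature, high CO pressure and a dry, diol-free substrate should hold the catalyst on the lactone pathway.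

Step 5
Reactants: 7 (4R)-4-{2-[3,4-bis(benzyloxy)phenyl]ethyl}oxetan-2-one
Product: 8 (3R)-5-[3,4-bis(benzyloxy)phenyl]-3-hydroxy-N-methoxy-N-methylpentanamide
Conditions: MeNHOMe·HCl (3 equiv), Me2AlCl (3 equiv), CH2Cl2, −30 °C → rt; aq. potassium sodium tartrate
Reagents that add atoms: N,O-dimethylhydroxylamine hydrochloride, CNOC.Cl
Why: Weinreb aminolysis, in which the chloroaluminium amide formed in situ attacks the strained lactone carbonyl C5 and cleaves the acyl–O3 bond, not the C3–O3 bond, so the hydroxy amide should form with C3 intact and with C5 at the oxidation level needed for a single organometallic addition.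

Step 6
Reactants: 9 2-[4-(benzyloxy)phenyl]ethanol
Product: 10 1-(benzyloxy)-4-(2-bromoethyl)benzene
Conditions: CBr4 (1.2 equiv), PPh3 (1.25 equiv), CH2Cl2, 0 °C → rt
Reagents that add atoms: carbon tetrabromide, BrC(Br)(Br)Br
Why: Appel reaction, in which the primary alcohol is activated as an alkoxyphosphonium ion and displaced by bromide in an SN2 step under neutral conditions that leave the aryl benzyl ether untouched.

Step 7
Reactants: 8 (3R)-5-[3,4-bis(benzyloxy)phenyl]-3-hydroxy-N-methoxy-N-methylpentanamide; 10 1-(benzyloxy)-4-(2-bromoethyl)benzene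
Product: 12 (5R)-1-[4-(benzyloxy)phenyl]-7-[3,4-bis(benzyloxy)phenyl]-5-hydroxyheptan-3-one, via 2-[4-(benzyloxy)phenyl]ethylmagnesium bromide 11 (not isolated)
Conditions: 10 (3.2 equiv), Mg turnings, I2 (cat.), THF, rt → 45 °C; then 8, THF, −20 → 0 °C; aq. NH4Cl
Reagents that add atoms: none
Why: Weinreb ketone synthesis, in which the Grignard reagent formed in situ first removes the O3–H proton and a second equivalent adds to the amide carbonyl C5 to give a chelated magnesium N-methoxy aminal that resists further addition and collapses to the ketone only on aqueous quench, forming C5–C6 without touching C3.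

Step 8
Reactants: 12 (5R)-1-[4-(benzyloxy)phenyl]-7-[3,4-bis(benzyloxy)phenyl]-5-hydroxyheptan-3-one; 13 acetaldehyde
Product: 15 (3R,5R)-7-[4-(benzyloxy)phenyl]-1-[3,4-bis(benzyloxy)phenyl]-5-hydroxyheptan-3-yl acetate, via acetaldehyde hemiacetal 14 (not isolated)
Conditions: 13 (6 equiv, freshly distilled), SmI2 (0.2 equiv, 0.1 M in THF), THF, −10 °C; aq. NaHCO3
Reagents that add atoms: none
Why: Evans–Tishchenko reduction, in which the samarium catalyst ties the hemiacetal formed from O3–H and acetaldehyde to the C5 ketone in a chair-like six-membered transition state, so the hemiacetal hydrogen is delivered intramolecularly to the ketone, which should set C5 as R (anti-1,3) and at the same time turn the hemiacetal carbon into the acetyl group on O3 while O5 stays free.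

Step 9
Reactants: 15 (3R,5R)-7-[4-(benzyloxy)phenyl]-1-[3,4-bis(benzyloxy)phenyl]-5-hydroxyheptan-3-yl acetate
Product: 16 (3R,5R)-1-(3,4-dihydroxyphenyl)-5-hydroxy-7-(4-hydroxyphenyl)heptan-3-yl acetate
Conditions: H2 (1 atm), 10% Pd/C, EtOAc, rt; filtration under argon
Reagents that add atoms: none
Why: Heterogeneous catalytic hydrogenolysis should cleave the three aryl benzyl ethers to toluene under neutral, aprotic conditions in which the secondary acetate neither hydrolyses nor migrates from O3 to O5 and the two carbinol stereocentres are not affected.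

Compound list
1 | 3,4-bis(benzyloxy)benzyl chloride | ClCc1ccc(OCc2ccccc2)c(OCc2ccccc2)c1 | starting material
2 | allylmagnesium bromide | C=CC[Mg]Br | starting material
3 | 1,2-bis(benzyloxy)-4-(but-3-en-1-yl)benzene | C=CCCc1ccc(OCc2ccccc2)c(OCc2ccccc2)c1 | intermediate
4 | rac-2-{2-[3,4-bis(benzyloxy)phenyl]ethyl}oxirane | C1OC1CCc1ccc(OCc2ccccc2)c(OCc2ccccc2)c1 | intermediate
5 | (2R)-2-{2-[3,4-bis(benzyloxy)phenyl]ethyl}oxirane | C1O[C@@H]1CCc1ccc(OCc2ccccc2)c(OCc2ccccc2)c1 | intermediate
6 | carbon monoxide | [C-]#[O+] | starting material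
7 | (4R)-4-{2-[3,4-bis(benzyloxy)phenyl]ethyl}oxetan-2-one | O=C1C[C@@H](CCc2ccc(OCc3ccccc3)c(OCc3ccccc3)c2)O1 | intermediate
8 | (3R)-5-[3,4-bis(benzyloxy)phenyl]-3-hydroxy-N-methoxy-N-methylpentanamide | CON(C)C(=O)C[C@H](O)CCc1ccc(OCc2ccccc2)c(OCc2ccccc2)c1 | intermediate
9 | 2-[4-(benzyloxy)phenyl]ethanol | OCCc1ccc(OCc2ccccc2)cc1 | starting material
10 | 1-(benzyloxy)-4-(2-bromoethyl)benzene | BrCCc1ccc(OCc2ccccc2)cc1 | intermediate
11 | 2-[4-(benzyloxy)phenyl]ethylmagnesium bromide (formed in the flask, not isolated) | Br[Mg]CCc1ccc(OCc2ccccc2)cc1 | intermediate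
12 | (5R)-1-[4-(benzyloxy)phenyl]-7-[3,4-bis(benzyloxy)phenyl]-5-hydroxyheptan-3-one | O=C(CCc1ccc(OCc2ccccc2)cc1)C[C@H](O)CCc1ccc(OCc2ccccc2)c(OCc2ccccc2)c1 | intermediate
13 | acetaldehyde | CC=O | starting material
14 | (5R)-1-[4-(benzyloxy)phenyl]-7-[3,4-bis(benzyloxy)phenyl]-5-(1-hydroxyethoxy)heptan-3-one (hemiacetal, configuration at the hemiacetal carbon undefined, not isolated) | CC(O)O[C@H](CCc1ccc(OCc2ccccc2)c(OCc2ccccc2)c1)CC(=O)CCc1ccc(OCc2ccccc2)cc1 | intermediate
15 | (3R,5R)-7-[4-(benzyloxy)phenyl]-1-[3,4-bis(benzyloxy)phenyl]-5-hydroxyheptan-3-yl acetate | CC(=O)O[C@H](CCc1ccc(OCc2ccccc2)c(OCc2ccccc2)c1)C[C@H](O)CCc1ccc(OCc2ccccc2)cc1 | intermediate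
16 | (3R,5R)-1-(3,4-dihydroxyphenyl)-5-hydroxy-7-(4-hydroxyphenyl)heptan-3-yl acetate | CC(=O)O[C@H](CCc1ccc(O)c(O)c1)C[C@H](O)CCc1ccc(O)cc1 | target

Total step count: 9.
Longest linear sequence: 8 steps (steps 1–5 and 7–9, from 1 to 16); step 6 is a one-step side branch that joins at step 7.

Steps most likely to fail

Step 4. The moisture-sensitive ion-pair catalyst may be deactivated by traces of water or diol carried over from the resolution. The oxirane may also isomerise to the methyl ketone under Lewis acid, or the lactone may carbonylate further or polymerise by ring opening. Each of these would erode conversion to 7. The fallback delivers C5 as a dithiane carbon instead of carbon monoxide (Corey–Seebach acyl-anion chemistry). It sets out from 5, uses 10 as the ring B component, and comes back to the route at 12, so steps 4, 5 and 7 are bypassed. Commercial 1,3-dithiane is lithiated (n-BuLi, THF, −30 °C) and alkylated with 10 to give 2-{2-[4-(benzyloxy)phenyl]ethyl}-1,3-dithiane F1. This is lithiated again (n-BuLi, THF/HMPA, −78 °C) and should open 5 at the terminal carbon C4 to give (2R)-4-[3,4-bis(benzyloxy)phenyl]-1-(2-{2-[4-(benzyloxy)phenyl]ethyl}-1,3-dithian-2-yl)butan-2-ol F2, with C3 unchanged. Hydrolysis of the thioacetal (MeI, CaCO3, MeCN/H2O, 40 °C) should then give 12.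

Step 7. The magnesium alkoxide formed from the free hydroxyl may aggregate and stall the addition, or it may fragment by retro-aldol cleavage or β-elimination. Wurtz coupling during formation of the Grignard reagent may also leave too little nucleophile. The fallback masks O3 so that one equivalent of reagent meets a neutral amide. It sets out from 8 and comes back at 12. Silylation (TESCl, imidazole, DMF, 0 °C) gives (3R)-5-[3,4-bis(benzyloxy)phenyl]-N-methoxy-N-methyl-3-[(triethylsilyl)oxy]pentanamide F3. Addition of 11 (1.3 equiv, THF, 0 °C) gives (5R)-1-[4-(benzyloxy)phenyl]-7-[3,4-bis(benzyloxy)phenyl]-5-[(triethylsilyl)oxy]heptan-3-one F4. Mild desilylation (HF·pyridine, THF/pyridine, 0 °C) should release 12.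

Step 8. The volatile, enolisable acetaldehyde may be lost to evaporation and self-condensation before hydride transfer, or the samarium alkoxide may promote 1,3-acetyl migration between O3 and O5 on prolonged reaction. The fallback separates reduction from acetylation. It sets out from 12 and comes back at 16, using the conditions of step 9 for its last operation. The same directed reduction with non-enolisable benzaldehyde (PhCHO, SmI2 0.2 equiv, THF, −10 °C) gives (3R,5R)-7-[4-(benzyloxy)phenyl]-1-[3,4-bis(benzyloxy)phenyl]-5-hydroxyheptan-3-yl benzoate F5, which fixes C5 and marks O3. Neutral benzylation of O5 (2-benzyloxy-1-methylpyridinium triflate, MgO, PhCF3, 85 °C) gives (3R,5R)-5-(benzyloxy)-7-[4-(benzyloxy)phenyl]-1-[3,4-bis(benzyloxy)phenyl]heptan-3-yl benzoate F6. Methanolysis (K2CO3, MeOH/THF) gives (3R,5R)-5-(benzyloxy)-7-[4-(benzyloxy)phenyl]-1-[3,4-bis(benzyloxy)phenyl]heptan-3-ol F7. Acetylation (Ac2O, pyridine, DMAP cat.) gives (3R,5R)-5-(benzyloxy)-7-[4-(benzyloxy)phenyl]-1-[3,4-bis(benzyloxy)phenyl]heptan-3-yl acetate F8. Hydrogenolysis of all four benzyl ethers (H2, Pd/C, EtOAc) should give 16.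

Further compounds
F1 | step 4 | 2-{2-[4-(benzyloxy)phenyl]ethyl}-1,3-dithiane | C1CSC(CCc2ccc(OCc3ccccc3)cc2)SC1
F2 | step 4 | (2R)-4-[3,4-bis(benzyloxy)phenyl]-1-(2-{2-[4-(benzyloxy)phenyl]ethyl}-1,3-dithian-2-yl)butan-2-ol | O[C@H](CCc1ccc(OCc2ccccc2)c(OCc2ccccc2)c1)CC1(CCc2ccc(OCc3ccccc3)cc2)SCCCS1
F3 | step 7 | (3R)-5-[3,4-bis(benzyloxy)phenyl]-N-methoxy-N-methyl-3-[(triethylsilyl)oxy]pentanamide | CON(C)C(=O)C[C@H](O[Si](CC)(CC)CC)CCc1ccc(OCc2ccccc2)c(OCc2ccccc2)c1
F4 | step 7 | (5R)-1-[4-(benzyloxy)phenyl]-7-[3,4-bis(benzyloxy)phenyl]-5-[(triethylsilyl)oxy]heptan-3-one | O=C(CCc1ccc(OCc2ccccc2)cc1)C[C@H](O[Si](CC)(CC)CC)CCc1ccc(OCc2ccccc2)c(OCc2ccccc2)c1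
F5 | step 8 | (3R,5R)-7-[4-(benzyloxy)phenyl]-1-[3,4-bis(benzyloxy)phenyl]-5-hydroxyheptan-3-yl benzoate | O=C(O[C@H](CCc1ccc(OCc2ccccc2)c(OCc2ccccc2)c1)C[C@H](O)CCc1ccc(OCc2ccccc2)cc1)c1ccccc1
F6 | step 8 | (3R,5R)-5-(benzyloxy)-7-[4-(benzyloxy)phenyl]-1-[3,4-bis(benzyloxy)phenyl]heptan-3-yl benzoate | O=C(O[C@H](CCc1ccc(OCc2ccccc2)c(OCc2ccccc2)c1)C[C@H](OCc1ccccc1)CCc1ccc(OCc2ccccc2)cc1)c1ccccc1
F7 | step 8 | (3R,5R)-5-(benzyloxy)-7-[4-(benzyloxy)phenyl]-1-[3,4-bis(benzyloxy)phenyl]heptan-3-ol | O[C@H](CCc1ccc(OCc2ccccc2)c(OCc2ccccc2)c1)C[C@H](OCc1ccccc1)CCc1ccc(OCc2ccccc2)cc1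
F8 | step 8 | (3R,5R)-5-(benzyloxy)-7-[4-(benzyloxy)phenyl]-1-[3,4-bis(benzyloxy)phenyl]heptan-3-yl acetate | CC(=O)O[C@H](CCc1ccc(OCc2ccccc2)c(OCc2ccccc2)c1)C[C@H](OCc1ccccc1)CCc1ccc(OCc2ccccc2)cc1
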